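**Plan**
- Retrosynthesis: the hydroquinone ring B is raised to its quinone, and the ring B C–O bond of the diaryl ether is cut. This opens the 21-membered ring to a seco 2-bromo-6-alkyl-1,4-benzoquinone that carries a free 5-alkylresorcinol (ring A).
- The tetradecyl tether is then cut at its two benzylic C–C bonds (as alkenes) into a ring B aldehyde (one carbon), a C12 hydroxy phosphonium linker and a ring A benzylic phosphonium salt (one carbon).
- Forward: bromination and methylation give the ring B aldehyde; two Wittig reactions with an alcohol oxidation between them join linker and ring A; diimide saturates the tether; BBr3 frees four phenols; Ag2O oxidizes only ring B; the macrocycle (the only ring formed) closes; Na2S2O4 returns the hydroquinone.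
- Enabling feature: ring B is a 2-aryloxy-6-alkylhydroquinone, a reduced quinone whose ether-bearing carbon C2 is the β-carbon of an enedione, and the two oxygens of ring A are equivalent until the ring closes.
- Stereochemistry: the target has no stereocentre; the alkene geometry of the Wittig products is erased by the reduction.

Key step: step 10

Assumption: the ring A Wittig salt (3,5-dimethoxybenzyl)triphenylphosphonium bromide is taken as a catalogue reagent.

**Step 1**
Reactants: 1 2-hydroxy-5-methoxybenzaldehyde
Product: 2 3-bromo-2-hydroxy-5-methoxybenzaldehyde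
Conditions: Br2, NaOAc, AcOH, rt
Reagents that add atoms: bromine, BrBr
Why: Electrophilic aromatic bromination in which the free phenol directs to its only open ortho position (its para position carries the methoxy group) while acetate buffers the HBr.

**Step 2**
Reactants: 2 3-bromo-2-hydroxy-5-methoxybenzaldehyde
Product: 3 3-bromo-2,5-dimethoxybenzaldehyde
Conditions: MeI, K2CO3, DMF, rt
Reagents that add atoms: iodomethane, CI
Why: Williamson O-methylation of the phenoxide, which fixes ring B as a para-dimethoxyarene with bromine and the formyl group flanking one methoxy group.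

**Step 3**
Reactants: 4 12-bromododecan-1-ol
Product: 5 (12-hydroxydodecyl)triphenylphosphonium bromide
Conditions: PPh3, MeCN, reflux
Reagents that add atoms: triphenylphosphine, c1ccc(cc1)P(c1ccccc1)c1ccccc1
Why: SN2 quaternization of the phosphine by the primary bromide, which needs no protection of the remote hydroxyl.

**Step 4**
Reactants: 5 (12-hydroxydodecyl)triphenylphosphonium bromide; 3 3-bromo-2,5-dimethoxybenzaldehyde
Product: 7 13-(3-bromo-2,5-dimethoxyphenyl)tridec-12-en-1-ol (mixture of alkene isomers), via sodium alkoxide ylide 6 (not isolated)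
Conditions: NaN(SiMe3)2 (2 equiv), THF, 0 °C; then 3, −78 °C to rt; then H2O
Reagents that add atoms: none
Why: Wittig olefination in which two equivalents of amide base generate the non-stabilized ylide together with its alkoxide, which condenses with the non-enolizable aldehyde without touching the aryl bromide.

**Step 5**
Reactants: 7 13-(3-bromo-2,5-dimethoxyphenyl)tridec-12-en-1-ol
Product: 8 13-(3-bromo-2,5-dimethoxyphenyl)tridec-12-enal
Conditions: Dess–Martin periodinane, CH2Cl2, rt
Reagents that add atoms: none
Why: Dess–Martin oxidation of the primary alcohol stops cleanly at the aldehyde and leaves the styrenyl alkene and the electron-rich arene alone.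

**Step 6**
Reactants: 8 13-(3-bromo-2,5-dimethoxyphenyl)tridec-12-enal; 9 (3,5-dimethoxybenzyl)triphenylphosphonium bromide
Product: 11 1-bromo-3-[14-(3,5-dimethoxyphenyl)tetradeca-1,13-dien-1-yl]-2,5-dimethoxybenzene (mixture of alkene isomers), via benzylidene ylide 10 (not isolated)
Conditions: NaN(SiMe3)2, THF, 0 °C; then 8, −78 °C to rt
Reagents that add atoms: none
Why: Wittig olefination of the aliphatic aldehyde with a semi-stabilized benzylic ylide, reactive yet only weakly basic, attaches ring A and completes the fourteen-carbon tether.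

**Step 7**
Reactants: 11 1-bromo-3-[14-(3,5-dimethoxyphenyl)tetradeca-1,13-dien-1-yl]-2,5-dimethoxybenzene
Product: 12 1-bromo-3-[14-(3,5-dimethoxyphenyl)tetradecyl]-2,5-dimethoxybenzene
Conditions: TsNHNH2 (excess), NaOAc, DME/H2O, reflux
Reagents that add atoms: none
Why: Diimide reduction, in which diimide released from the sulfonyl hydrazide transfers H2 in a concerted syn fashion to both 1,2-disubstituted alkenes and cannot cleave the aryl C–Br bond that hydrogenation over palladium would endanger.

**Step 8**
Reactants: 12 1-bromo-3-[14-(3,5-dimethoxyphenyl)tetradecyl]-2,5-dimethoxybenzene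
Product: 13 2-bromo-6-[14-(3,5-dihydroxyphenyl)tetradecyl]benzene-1,4-diol
Conditions: BBr3 (excess), CH2Cl2, −78 °C to rt; then degassed H2O, Ar
Reagents that add atoms: none
Why: Lewis-acid cleavage of aryl methyl ethers, in which BBr3 coordinates each methoxy oxygen and bromide removes the methyl group by SN2, frees all four phenols while the aryl bromide and the tether stay untouched.

**Step 9**
Reactants: 13 2-bromo-6-[14-(3,5-dihydroxyphenyl)tetradecyl]benzene-1,4-diol
Product: 14 2-bromo-6-[14-(3,5-dihydroxyphenyl)tetradecyl]-1,4-benzoquinone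
Conditions: Ag2O, Na2SO4, Et2O, rt, dark; filtered and used at once
Reagents that add atoms: none
Why: Selective hydroquinone-to-quinone oxidation, because Ag2O is a mild neutral oxidant for para-dihydroxybenzenes whereas the meta-dihydroxy ring A cannot form a quinone and is much harder to oxidize.

**Step 10**
Reactants: 14 2-bromo-6-[14-(3,5-dihydroxyphenyl)tetradecyl]-1,4-benzoquinone
Product: 16 macrocyclic 2-aryloxy-6-alkyl-1,4-benzoquinone (quinone form of the target), via caesium phenoxide 15 (not isolated)
Conditions: Cs2CO3, degassed DMF, syringe-pump addition of 14 (final about 1 mM), rt, Ar; pH 5 buffer work-up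
Reagents that add atoms: none
Why: Cs2CO3 converts one of the two equivalent ring A hydroxyls into the caesium phenoxide 15, whose oxygen adds to the bromine-bearing C2 of the tethered quinone (the β-carbon of the C2=C3–C4=O enone) to give an enolate that expels bromide and restores the quinone. The closest known reaction type is the replacement of halogen in halo-1,4-benzoquinones by phenoxides through addition–elimination, used here within one molecule under pseudo-high dilution. The 21-membered ring closes in 21-exo-trig mode, the attacked C2=C3 double bond lying outside the new ring. No stereocentre is created. The step needs O-attack at C2 in preference to C-attack by the resorcinol ring or oxygen addition at C3 or C5: only the adduct at C2 can collapse irreversibly by loss of bromide while the others revert, a dissociated caesium phenoxide in DMF reacts through oxygen, and the equivalence of the two ring A oxygens means either one leads to the same macrocycle. Slow addition keeps the stationary concentration of 15 low so that ring closure outruns chain-to-chain coupling.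

**Step 11**
Reactants: 16 macrocyclic 2-aryloxy-6-alkyl-1,4-benzoquinone
Product: 17 target CNP0393720.0 (macrocyclic 2-aryloxy-6-alkylbenzene-1,4-diol)
Conditions: Na2S2O4, THF/H2O, rt, Ar
Reagents that add atoms: none
Why: Dithionite reduction of the quinone to the hydroquinone is a two-electron, two-proton transfer that leaves the diaryl ether and the ring A phenol untouched and should deliver the target directly.

**Compound list**
1 | 2-hydroxy-5-methoxybenzaldehyde | O=Cc1cc(OC)ccc1O | starting material
2 | 3-bromo-2-hydroxy-5-methoxybenzaldehyde | O=Cc1cc(OC)cc(Br)c1O | intermediate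
3 | 3-bromo-2,5-dimethoxybenzaldehyde | O=Cc1cc(OC)cc(Br)c1OC | intermediate
4 | 12-bromododecan-1-ol | OCCCCCCCCCCCCBr | starting material
5 | (12-hydroxydodecyl)triphenylphosphonium bromide | OCCCCCCCCCCCC[P+](c1ccccc1)(c1ccccc1)c1ccccc1.[Br-] | intermediate
6 | sodium 12-(triphenylphosphoranylidene)dodecan-1-olate (alkoxide ylide, not isolated) | [Na+].[O-]CCCCCCCCCCCC=P(c1ccccc1)(c1ccccc1)c1ccccc1 | intermediate
7 | 13-(3-bromo-2,5-dimethoxyphenyl)tridec-12-en-1-ol (alkene isomer mixture) | OCCCCCCCCCCCC=Cc1cc(OC)cc(Br)c1OC | intermediate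
8 | 13-(3-bromo-2,5-dimethoxyphenyl)tridec-12-enal (alkene isomer mixture) | O=CCCCCCCCCCCC=Cc1cc(OC)cc(Br)c1OC | intermediate
9 | (3,5-dimethoxybenzyl)triphenylphosphonium bromide | COc1cc(C[P+](c2ccccc2)(c2ccccc2)c2ccccc2)cc(OC)c1.[Br-] | starting material
10 | (3,5-dimethoxybenzylidene)triphenylphosphorane (ylide, not isolated) | COc1cc(C=P(c2ccccc2)(c2ccccc2)c2ccccc2)cc(OC)c1 | intermediate
11 | 1-bromo-3-[14-(3,5-dimethoxyphenyl)tetradeca-1,13-dien-1-yl]-2,5-dimethoxybenzene (alkene isomer mixture) | COc1cc(C=CCCCCCCCCCCCC=Cc2cc(OC)cc(Br)c2OC)cc(OC)c1 | intermediate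
12 | 1-bromo-3-[14-(3,5-dimethoxyphenyl)tetradecyl]-2,5-dimethoxybenzene | COc1cc(CCCCCCCCCCCCCCc2cc(OC)cc(Br)c2OC)cc(OC)c1 | intermediate
13 | 2-bromo-6-[14-(3,5-dihydroxyphenyl)tetradecyl]benzene-1,4-diol | Oc1cc(O)cc(CCCCCCCCCCCCCCc2cc(O)cc(Br)c2O)c1 | intermediate
14 | 2-bromo-6-[14-(3,5-dihydroxyphenyl)tetradecyl]-1,4-benzoquinone | Oc1cc(O)cc(CCCCCCCCCCCCCCC2=CC(=O)C=C(Br)C2=O)c1 | intermediate
15 | caesium mono-phenoxide of 14 (not isolated) | [Cs+].[O-]c1cc(O)cc(CCCCCCCCCCCCCCC2=CC(=O)C=C(Br)C2=O)c1 | intermediate
16 | macrocyclic 2-aryloxy-6-alkyl-1,4-benzoquinone, quinone form of the target (21-membered ring) | Oc1cc2cc(c1)OC1=CC(=O)C=C(C1=O)CCCCCCCCCCCCCC2 | intermediate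
17 | CNP0393720.0, macrocyclic 2-aryloxy-6-alkylbenzene-1,4-diol with one free ring A hydroxyl | Oc1cc2cc(c1)Oc1cc(O)cc(c1O)CCCCCCCCCCCCCC2 | target

**Count**
Total steps: 11. Longest linear sequence: 10 steps (1 → 2 → 3 → 7 → 8 → 11 → 12 → 13 → 14 → 16 → 17).

**Steps most likely to fail**

Step 10 (key step). What may go wrong: the phenoxide may attack through a ring carbon, the benzylic position of the alkylquinone may be deprotonated towards a quinone methide, or chains may couple with one another faster than the ring closes. Fallback: the same aryl ether bond is made by a copper-catalysed intramolecular Ullmann coupling with ring B kept as its dimethyl ether. It sets out from aldehyde 8. [3,5-Bis(benzyloxy)benzyl]triphenylphosphonium bromide F1, made from 3,5-bis(benzyloxy)benzyl bromide and PPh3, is deprotonated with NaN(SiMe3)2 and condensed with 8 to give 1-bromo-3-{14-[3,5-bis(benzyloxy)phenyl]tetradeca-1,13-dien-1-yl}-2,5-dimethoxybenzene F2. Diimide (TsNHNH2, NaOAc) saturates it to 1-bromo-3-{14-[3,5-bis(benzyloxy)phenyl]tetradecyl}-2,5-dimethoxybenzene F3. BCl3 with pentamethylbenzene in CH2Cl2 at −78 °C removes only the benzyl ethers and gives 5-[14-(3-bromo-2,5-dimethoxyphenyl)tetradecyl]benzene-1,3-diol F4. CuI, N,N-dimethylglycine and Cs2CO3 in dioxane at 90 °C under high dilution should close the ring to the ring B dimethyl ether of the target macrocycle F5. BBr3 in CH2Cl2 then cleaves the two methyl ethers, and the route is rejoined at the target 17.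

Step 9. What may go wrong: the oxidant may also attack the free resorcinol ring (oxidative coupling), or the new quinone may condense with ring A of a second molecule during isolation. Fallback: ring A is masked while ring B is oxidized. It sets out from 13. TBSCl and imidazole in DMF give the tetrakis(tert-butyldimethylsilyl) ether of 13 F6. (NH4)2Ce(NO3)6 in MeCN/H2O at 0 °C desilylates the para-bis(silyloxy) ring oxidatively to 2-bromo-6-{14-[3,5-bis(tert-butyldimethylsilyloxy)phenyl]tetradecyl}-1,4-benzoquinone F7. Aqueous HF in MeCN removes the two remaining silyl ethers without harming the quinone, and the route is rejoined at 14.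

Step 6. What may go wrong: the α-methylene aldehyde 8 may be enolized by the ylide or by residual amide base and condense with itself, or it may oxidize and oligomerize before use, so that the olefination stalls. Fallback: the polarity of the olefination is reversed so that no enolizable aldehyde is involved. It sets out from alcohol 7. I2, PPh3 and imidazole give 1-bromo-3-(13-iodotridec-1-en-1-yl)-2,5-dimethoxybenzene F8. PPh3 in MeCN at reflux gives [13-(3-bromo-2,5-dimethoxyphenyl)tridec-12-en-1-yl]triphenylphosphonium iodide F9. Its ylide (NaN(SiMe3)2, THF) is condensed with commercial 3,5-dimethoxybenzaldehyde, and the route is rejoined at diene 11.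

**Further compounds**
F1 | step 10 | [3,5-bis(benzyloxy)benzyl]triphenylphosphonium bromide | [Br-].c1ccc(cc1)COc1cc(C[P+](c2ccccc2)(c2ccccc2)c2ccccc2)cc(OCc2ccccc2)c1
F2 | step 10 | 1-bromo-3-{14-[3,5-bis(benzyloxy)phenyl]tetradeca-1,13-dien-1-yl}-2,5-dimethoxybenzene | COc1cc(Br)c(OC)c(C=CCCCCCCCCCCCC=Cc2cc(OCc3ccccc3)cc(OCc3ccccc3)c2)c1
F3 | step 10 | 1-bromo-3-{14-[3,5-bis(benzyloxy)phenyl]tetradecyl}-2,5-dimethoxybenzene | COc1cc(Br)c(OC)c(CCCCCCCCCCCCCCc2cc(OCc3ccccc3)cc(OCc3ccccc3)c2)c1
F4 | step 10 | 5-[14-(3-bromo-2,5-dimethoxyphenyl)tetradecyl]benzene-1,3-diol | Oc1cc(O)cc(CCCCCCCCCCCCCCc2cc(OC)cc(Br)c2OC)c1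
F5 | step 10 | ring B dimethyl ether of the target macrocycle | Oc1cc2cc(c1)Oc1cc(OC)cc(c1OC)CCCCCCCCCCCCCC2
F6 | step 9 | tetrakis(tert-butyldimethylsilyl) ether of 13 | CC(C)(C)[Si](C)(C)Oc1cc(O[Si](C)(C)C(C)(C)C)cc(CCCCCCCCCCCCCCc2cc(O[Si](C)(C)C(C)(C)C)cc(Br)c2O[Si](C)(C)C(C)(C)C)c1
F7 | step 9 | 2-bromo-6-{14-[3,5-bis(tert-butyldimethylsilyloxy)phenyl]tetradecyl}-1,4-benzoquinone | CC(C)(C)[Si](C)(C)Oc1cc(O[Si](C)(C)C(C)(C)C)cc(CCCCCCCCCCCCCCC2=CC(=O)C=C(Br)C2=O)c1
F8 | step 6 | 1-bromo-3-(13-iodotridec-1-en-1-yl)-2,5-dimethoxybenzene | ICCCCCCCCCCCC=Cc1cc(OC)cc(Br)c1OC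
F9 | step 6 | [13-(3-bromo-2,5-dimethoxyphenyl)tridec-12-en-1-yl]triphenylphosphonium iodide | [I-].COc1cc(Br)c(OC)c(C=CCCCCCCCCCCC[P+](c2ccccc2)(c2ccccc2)c2ccccc2)c1
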